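## Analysis of the target

The target is an open-chain C17 polyketide acid with no ring in the chain. C1–C5 is a (2E,4E)-2-methyldienoic acid, C6–C11 carries five stereocentres (C6–Me, C7–OH, C8H2, C9–OH, C10–Me, C11–OH), and C12–C17 is a (12E,14E,16E)-triene with methyl groups on C12 and C16 that ends at C4 of a 2-methyl-1,3-oxazole ring. The SMILES reads 6S,7R,9S,10S,11R, which in the zigzag chain means 6,7-anti, 7,9-syn, 9,10-anti, 10,11-syn and 9,11-anti.

The feature on which the plan rests is that C6–C10 is locally mirror-symmetric. A plane through C8 maps C7–OH onto C9–OH and C6–Me onto C10–Me; the descriptors 6S/10S hide this only through the priority rules. If C5 and C11 were the same kind of carbon, C5–C11 would be a meso compound. The fifth centre, C11, sits next to C10 in the Felkin (syn) relation.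

Sensitive groups: the C11 hydroxyl is allylic to an electron-rich oxazolyl triene and should ionise under acid; the triene is sensitive to light and oxygen; H–C6 is allylic and γ to the dienoate. The difficulty is that the five stereocentres are interrupted by the C8 methylene, so 1,2-induction cannot run through the array. In a linear approach each centre costs its own chiral reagent, and the three hydroxyls must be told apart by protecting groups between two polyenes that tolerate little.

## Retrosynthetic reasoning

**29 ⇐ 28 ⇐ 27.** The acid is released last by saponification of ethyl ester 28, which comes from bis-silyl ether 27 by fluoride-mediated desilylation. Only silicon protection is used, so no acid is needed once the C11 carbinol exists.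

**27 ⇐ 17 + 25 (C11–C12).** This cut removes the whole oxazolyl triene as one late fragment, the alkenyl iodide 25. It also makes C11 from an aldehyde carbon whose α-neighbour C10 is already set. The forward step is a chromium/nickel-mediated alkenylation of aldehyde 17. It must react at the aldehyde and not at the dienoate, and must give the Felkin (10,11-syn) alcohol. Cutting at C13–C14 instead would require C11 to be set and protected earlier.

**25 ⇐ 23 ⇐ 21 ⇐ 20 ⇐ 18 + 19 (and 22).** The triene is unravelled one alkene at a time. The C12 iodide comes from syn-hydrometallation of the methyl alkyne in 23. The C13–C14 bond comes from alkynylation of dienyl iodide 21 with propyne 22. C14 comes from iodo-olefination of enal 20, and C16=C17 from a Wittig reaction of oxazole aldehyde 18 with ylide 19. Each geometry is set by a step with an inherent E or syn preference.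

**17 ⇐ 16 ⇐ 15 ⇐ 13 ⇐ 11 ⇐ 10 (C2=C3 and C4=C5).** The dienoate is cut at both double bonds. Two Wittig reactions with the stabilised ylides 14 and 12 are base-free, so C6, α to aldehyde 11, is not put at risk. The acetate on the C11 oxygen survives both and is then exchanged for the aldehyde of 17.

**10 ⇐ 9 (key disconnection; no skeletal bond is cut).** Erasing the difference between the two termini of 10 gives the meso diol 9. The forward step must tell two enantiotopic hydroxymethyl groups apart across seven carbons. In doing so it makes C6, C7, C9 and C10 a single enantiomer at once and delivers the termini differentiated. A lipase does this; no small reagent has a handle on a 1,7-diol of this kind.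

**9 ⇐ 7 ⇐ 6 (C6 and C10 together).** Both methyl-bearing centres are made in one two-directional hydroboration of the bis-isopropenyl compound 7. Each new centre is set anti to its silyloxy neighbour by acyclic 1,2-induction.

**6 ⇐ 4 ⇐ 1 + 2 (C7–C8).** The syn-diol 6 is meso, so the aldol 4 of enone 1 with enal 2 can be racemic. A chelation-controlled syn reduction converges both enantiomers of 4 on the same compound. No chiral reagent is used before the enzyme.

## Alternatives that were turned down

**Alternative 1:** The textbook route cuts C10–C11, then C8–C9 and C6–C7 one after another, with the triene closed at C13–C14 by a Stille coupling.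
- Forward key step: an Evans syn-aldol of a propionyl oxazolidinone with a three-carbon iodo-enal gives the adduct A1 (C9–C13, 10,11-syn). This is followed by acetate-aldol extension, directed 1,3-reductions, an anti-crotylation for C6/C7, olefination to the dienoate and the final cross-coupling.
- Reason for rejection: every stereocentre is bought separately with a stoichiometric auxiliary or chiral boron reagent. Three hydroxyls of similar environment must be differentiated by protecting-group changes. The longest linear sequence would exceed twenty steps and end in a tin coupling. The latent symmetry of C6–C10 is not used.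

**Alternative 2:** A convergent cut at C7–C8.
- Forward key step: a boron-mediated 1,5-anti aldol of the methyl ketone A2 (C8–C17, C11 oxygen as a 4-methoxybenzyl ether) with the aldehyde A3 (C1–C7), then a syn reduction at C9. The 7,11-anti and 7,9-syn relations fit.
- Reason for rejection: A3 has its only stereocentre α to the aldehyde and allylic to the dienoate. Epimerisation and migration of the C4=C5 bond into conjugation are expected under amine and boron-enolate conditions. The required 6,7-anti relation is the anti-Felkin one, so remote 1,5-induction must override the aldehyde's own bias. The benzyl-type ether needed at C11 for the induction must later be removed by oxidation or acid next to the triene. C10 and C11 would still need an auxiliary aldol beforehand.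

**Alternative 3:** A two-directional C–C bond formation that cuts C6–C7 and C9–C10 at once.
- Forward key step: an iridium-catalysed transfer-hydrogenative double anti-crotylation of propane-1,3-diol A4 to the diene-diol A5.
- Reason for rejection: one chiral catalyst sets both carbinols in the same absolute sense, so A5 is C2-symmetric with a 1,3-anti diol. The target needs the mirror-type (syn, pseudo-meso) array, in which the two ends have opposite absolute sense; this is the mismatched outcome of double catalyst control. Inverting one carbinol afterwards would also turn its Me/OH relation from anti to syn. The symmetry of the target is of the mirror kind, so only a step that distinguishes enantiotopic groups fits it.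

Key step: step 5

Assumption: the lipase is taken to acetylate the hydroxymethyl arm next to C10, by analogy with its preference for the (S)-type arm of 2-methylalkan-1-ols. Were the preference the opposite, the free and the acetylated terminus of 10 would exchange roles in the later steps at the cost of one protecting-group step.

## Route

Step 1
Reactants: 1 3-methylbut-3-en-2-one; 2 2-methylprop-2-enal (methacrolein)
Product: 4 rac-5-hydroxy-2,6-dimethylhepta-1,6-dien-3-one, via lithium dienolate 3 (not isolated)
Conditions: LiN(iPr)2, THF, −78 °C; then 2, −78 °C; AcOH quench at −78 °C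
Reagents that add atoms: none
Why: Kinetic deprotonation of the methyl group of 1 gives the cross-conjugated lithium enolate, which adds 1,2 to enal 2 at low temperature (directed aldol addition, C7–C8); the product is racemic on purpose, since both enantiomers converge on the same meso diol in step 2.

Step 2
Reactants: 4 rac-5-hydroxy-2,6-dimethylhepta-1,6-dien-3-one
Product: 6 meso-(3R,5S)-2,6-dimethylhepta-1,6-diene-3,5-diol, via diethylboron chelate 5 (not isolated)
Conditions: Et2BOMe, THF/MeOH 4:1, −78 °C; NaBH4, −78 °C; AcOH, then co-evaporation with MeOH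
Reagents that add atoms: none
Why: Narasaka–Prasad reduction: the boron chelate fixes a half-chair and external hydride is delivered axially, giving the 1,3-syn diol, which here is the meso compound; the chelated carbonyl is activated for 1,2-attack, so conjugate reduction of the isopropenyl ketone should stay minor.

Step 3
Reactants: 6 meso-(3R,5S)-2,6-dimethylhepta-1,6-diene-3,5-diol
Product: 7 meso-(3R,5S)-3,5-bis(tert-butyldimethylsilyloxy)-2,6-dimethylhepta-1,6-diene
Conditions: TBSOTf, 2,6-lutidine, CH2Cl2, −78 → 0 °C
Reagents that add atoms: tert-butyldimethylsilyl trifluoromethanesulfonate, CC(C)(C)[Si](C)(C)OS(=O)(=O)C(F)(F)F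
Why: Standard silylation of secondary allylic alcohols; the silyl ethers are inert to all later steps, do not chelate (important in step 15) and leave at the end with fluoride instead of acid.

Step 4
Reactants: 7 meso-(3R,5S)-3,5-bis(tert-butyldimethylsilyloxy)-2,6-dimethylhepta-1,6-diene
Product: 9 meso-(2R,3S,5R,6S)-3,5-bis(tert-butyldimethylsilyloxy)-2,6-dimethylheptane-1,7-diol, via bis(9-borabicyclononyl) adduct 8 (not isolated)
Conditions: 9-BBN (3 equiv), THF, 0 °C → rt; then aq NaOH, H2O2, 0 °C → rt
Reagents that add atoms: hydrogen peroxide, OO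
Why: Two-directional hydroboration–oxidation of the two 1,1-disubstituted alkenes: with the bulky dialkylborane each allylic centre reacts through the conformer of least allylic strain and boron adds anti to the C8 chain, which should set C6 and C10 anti to the adjacent silyloxy groups (acyclic 1,2-induction of the Still type); isomers from one wrong addition are diastereomers of 9 and are removed by chromatography here or at 10.

Step 5
Reactants: 9 meso-(2R,3S,5R,6S)-3,5-bis(tert-butyldimethylsilyloxy)-2,6-dimethylheptane-1,7-diol
Product: 10 (2R,3S,5R,6S)-3,5-bis(tert-butyldimethylsilyloxy)-7-hydroxy-2,6-dimethylheptyl acetate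
Conditions: immobilised Burkholderia cepacia lipase (Amano PS), vinyl acetate (5 equiv), tBuOMe, 30 °C
Reagents that add atoms: vinyl acetate, CC(=O)OC=C
Why: Lipase-catalysed desymmetrisation: the active-site serine is acetylated by vinyl acetate (the vinyl alcohol set free tautomerises, so the transfer is irreversible) and the acyl-enzyme passes the acetyl group to only one of the two enantiotopic hydroxymethyl groups of the meso diol. The closest known reaction type is the lipase monoacetylation of meso-2,4-dimethylpentane-1,5-diol and of meso polypropionate diols, where the β-methyl centre next to the reacting CH2OH is read by the enzyme pocket (chain in the large site, methyl in the medium site). No skeletal bond is formed, no ring is closed and no new stereocentre is made; instead the four centres C6, C7, C9 and C10, until now an achiral meso set, become one enantiomer in this single operation, the controlling element being the chiral active site and no group of the substrate. Two selectivities are needed, the C11 arm against the C5 arm and mono- against diacetylation. The first is secured by the substrate design: the only free hydroxyls are the two primary ones, each next to a methyl centre of opposite sense, while the silyl ethers keep O7 and O9 out of play and make the diol soluble in the non-polar medium the enzyme prefers. The second helps the first, because the minor mirror-image product still carries the fast-reacting arm and is acetylated again, so the optical purity of 10 should rise with conversion. The step also delivers the two termini in different form (OH on the C5 side, OAc on the C11 side), which is all the differentiation the rest of the route needs.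

Step 6
Reactants: 10 (2R,3S,5R,6S)-3,5-bis(tert-butyldimethylsilyloxy)-7-hydroxy-2,6-dimethylheptyl acetate
Product: 11 (2R,3S,5R,6R)-3,5-bis(tert-butyldimethylsilyloxy)-2,6-dimethyl-7-oxoheptyl acetate
Conditions: Dess–Martin periodinane, CH2Cl2, 0 °C → rt
Reagents that add atoms: none
Why: Dess–Martin oxidation of the primary alcohol under near-neutral conditions; the α-stereocentre C6 should not epimerise and the acetate and silyl ethers are untouched.

Step 7
Reactants: 11 (2R,3S,5R,6R)-3,5-bis(tert-butyldimethylsilyloxy)-2,6-dimethyl-7-oxoheptyl acetate; 12 2-(triphenylphosphoranylidene)acetaldehyde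
Product: 13 (2R,3S,5R,6S,7E)-3,5-bis(tert-butyldimethylsilyloxy)-2,6-dimethyl-9-oxonon-7-en-1-yl acetate
Conditions: 12 (1.5 equiv), toluene, 80 °C
Reagents that add atoms: none
Why: Wittig reaction with a stabilised formyl ylide gives the (E)-enal (C4=C5) without added base, so C6 keeps its configuration; the product enal is less electrophilic than the aliphatic aldehyde, which limits a second homologation.

Step 8
Reactants: 13 (2R,3S,5R,6S,7E)-3,5-bis(tert-butyldimethylsilyloxy)-2,6-dimethyl-9-oxonon-7-en-1-yl acetate; 14 ethyl 2-(triphenylphosphoranylidene)propanoate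
Product: 15 ethyl (2E,4E,6S,7R,9S,10R)-11-acetoxy-7,9-bis(tert-butyldimethylsilyloxy)-2,6,10-trimethylundeca-2,4-dienoate
Conditions: 14 (1.5 equiv), CH2Cl2, 40 °C
Reagents that add atoms: none
Why: Wittig reaction of the enal with the stabilised α-methyl ylide gives the (E)-trisubstituted C2=C3 bond and completes the (2E,4E)-dienoate.

Step 9
Reactants: 15 ethyl (2E,4E,6S,7R,9S,10R)-11-acetoxy-7,9-bis(tert-butyldimethylsilyloxy)-2,6,10-trimethylundeca-2,4-dienoate
Product: 16 ethyl (2E,4E,6S,7R,9S,10R)-7,9-bis(tert-butyldimethylsilyloxy)-11-hydroxy-2,6,10-trimethylundeca-2,4-dienoate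
Conditions: K2CO3 (0.5 equiv), EtOH, 0 °C → rt
Reagents that add atoms: none
Why: Base-catalysed transesterification removes the primary acetate; in ethanol the hindered conjugated ethyl ester can only exchange with itself, and short exposure at low temperature should avoid 1,3-silyl migration.

Step 10
Reactants: 16 ethyl (2E,4E,6S,7R,9S,10R)-7,9-bis(tert-butyldimethylsilyloxy)-11-hydroxy-2,6,10-trimethylundeca-2,4-dienoate
Product: 17 ethyl (2E,4E,6S,7R,9S,10S)-7,9-bis(tert-butyldimethylsilyloxy)-2,6,10-trimethyl-11-oxoundeca-2,4-dienoate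
Conditions: Dess–Martin periodinane, CH2Cl2, 0 °C → rt
Reagents that add atoms: none
Why: Dess–Martin oxidation as in step 6; the α-methyl-β-silyloxy aldehyde is used at once so that C10 does not epimerise.

Step 11
Reactants: 18 2-methyl-1,3-oxazole-4-carbaldehyde; 19 2-(triphenylphosphoranylidene)propanal
Product: 20 (2E)-2-methyl-3-(2-methyl-1,3-oxazol-4-yl)prop-2-enal
Conditions: 19 (1.2 equiv), toluene, 90 °C
Reagents that add atoms: none
Why: Wittig reaction of the heteroaryl aldehyde with the stabilised α-methyl formyl ylide gives the (E)-trisubstituted enal (C16=C17); the hindered, deactivated product enal should not react a second time.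

Step 12
Reactants: 20 (2E)-2-methyl-3-(2-methyl-1,3-oxazol-4-yl)prop-2-enal
Product: 21 4-[(1E,3E)-4-iodo-2-methylbuta-1,3-dien-1-yl]-2-methyl-1,3-oxazole
Conditions: CrCl2 (6 equiv), CHI3 (2 equiv), THF/1,4-dioxane, 0 °C → rt, dark
Reagents that add atoms: iodoform, IC(I)I
Why: Takai iodo-olefination: the geminal dichromium species formed from iodoform and divalent chromium adds to the aldehyde and eliminates to the (E)-vinyl iodide (C14=C15); the oxazole is inert.

Step 13
Reactants: 21 4-[(1E,3E)-4-iodo-2-methylbuta-1,3-dien-1-yl]-2-methyl-1,3-oxazole; 22 propyne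
Product: 23 2-methyl-4-[(1E,3E)-2-methylhepta-1,3-dien-5-yn-1-yl]-1,3-oxazole
Conditions: 22 (excess), PdCl2(PPh3)2 (3 mol%), CuI (6 mol%), Et3N, THF, 0 °C → rt
Reagents that add atoms: none
Why: Sonogashira coupling of a vinyl iodide with a terminal alkyne forms C13–C14 with retention of the alkene geometry at room temperature.

Step 14
Reactants: 23 2-methyl-4-[(1E,3E)-2-methylhepta-1,3-dien-5-yn-1-yl]-1,3-oxazole
Product: 25 4-[(1E,3E,5E)-6-iodo-2-methylhepta-1,3,5-trien-1-yl]-2-methyl-1,3-oxazole, via alkenylzirconocene chloride 24 (not isolated)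
Conditions: Cp2Zr(H)Cl (2 equiv), THF, rt → 40 °C, dark; then I2, THF, −20 °C
Reagents that add atoms: iodine, II
Why: Hydrozirconation is a syn addition and, after equilibration with excess Schwartz reagent, should place zirconium on the less hindered methyl-bearing carbon C12 remote from the diene; iodinolysis with retention gives the (E)-2-iodoalkene.

Step 15
Reactants: 17 ethyl (2E,4E,6S,7R,9S,10S)-7,9-bis(tert-butyldimethylsilyloxy)-2,6,10-trimethyl-11-oxoundeca-2,4-dienoate; 25 4-[(1E,3E,5E)-6-iodo-2-methylhepta-1,3,5-trien-1-yl]-2-methyl-1,3-oxazole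
Product: 27 ethyl (2E,4E,6S,7R,9S,10R,11R,12E,14E,16E)-7,9-bis(tert-butyldimethylsilyloxy)-11-hydroxy-2,6,10,12,16-pentamethyl-17-(2-methyl-1,3-oxazol-4-yl)heptadeca-2,4,12,14,16-pentaenoate, via alkenylchromium dichloride 26 (not isolated)
Conditions: 25 (1.5 equiv), CrCl2 (8 equiv), NiCl2 (0.1 equiv), DMSO, rt, dark
Reagents that add atoms: none
Why: Nozaki–Hiyama–Kishi reaction: zerovalent nickel inserts into the C–I bond, the alkenyl group passes to trivalent chromium and adds to the aldehyde only (the ester is inert), forming C11–C12; Felkin–Anh attack anti to the C9 chain, reinforced by the 1,3-anti preference of the non-chelating β-silyloxy group, should give the 10,11-syn, 9,11-anti alcohol (11R).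

Step 16
Reactants: 27 ethyl (2E,4E,6S,7R,9S,10R,11R,12E,14E,16E)-7,9-bis(tert-butyldimethylsilyloxy)-11-hydroxy-2,6,10,12,16-pentamethyl-17-(2-methyl-1,3-oxazol-4-yl)heptadeca-2,4,12,14,16-pentaenoate
Product: 28 ethyl (2E,4E,6S,7R,9S,10S,11R,12E,14E,16E)-7,9,11-trihydroxy-2,6,10,12,16-pentamethyl-17-(2-methyl-1,3-oxazol-4-yl)heptadeca-2,4,12,14,16-pentaenoate
Conditions: Bu4NF (6 equiv), THF, 0 °C → rt, dark
Reagents that add atoms: none
Why: Fluoride cleaves both secondary silyl ethers under basic, non-acidic conditions, which the acid-labile trienyl carbinol at C11 tolerates; no oxa-Michael ring closure onto the (E,E)-dienoate is geometrically possible.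

Step 17
Reactants: 28 ethyl (2E,4E,6S,7R,9S,10S,11R,12E,14E,16E)-7,9,11-trihydroxy-2,6,10,12,16-pentamethyl-17-(2-methyl-1,3-oxazol-4-yl)heptadeca-2,4,12,14,16-pentaenoate
Product: 29 (2E,4E,6S,7R,9S,10S,11R,12E,14E,16E)-7,9,11-trihydroxy-2,6,10,12,16-pentamethyl-17-(2-methyl-1,3-oxazol-4-yl)heptadeca-2,4,12,14,16-pentaenoic acid (target)
Conditions: LiOH (10 equiv), THF/EtOH/H2O 2:1:1, rt, dark; then AcOH to pH 5
Reagents that add atoms: lithium hydroxide, [Li+].[OH-]
Why: Saponification of the conjugated ethyl ester; no carbonyl is β to a hydroxyl, so neither retro-aldol nor elimination is open, and acidification stops at pH 5 to spare the C11 allylic alcohol.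

## Compound list

1 | 3-methylbut-3-en-2-one | CC(=C)C(C)=O | starting material
2 | 2-methylprop-2-enal (methacrolein) | CC(=C)C=O | starting material
3 | lithium 3-methylbuta-1,3-dien-2-olate (enolate of 1, formed in the flask) | [Li]OC(=C)C(C)=C | intermediate
4 | rac-5-hydroxy-2,6-dimethylhepta-1,6-dien-3-one | CC(=C)C(O)CC(=O)C(C)=C | intermediate
5 | O-diethylboryl derivative of 4 (boron chelate, formed in the flask) | CCB(CC)OC(CC(=O)C(C)=C)C(C)=C | intermediate
6 | meso-(3R,5S)-2,6-dimethylhepta-1,6-diene-3,5-diol | C=C(C)[C@@H](O)C[C@@H](O)C(C)=C | intermediate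
7 | meso-(3R,5S)-3,5-bis(tert-butyldimethylsilyloxy)-2,6-dimethylhepta-1,6-diene | C=C(C)[C@@H](O[Si](C)(C)C(C)(C)C)C[C@@H](O[Si](C)(C)C(C)(C)C)C(C)=C | intermediate
8 | 1,7-bis(9-borabicyclo[3.3.1]nonan-9-yl) adduct of 7 (formed in the flask) | B1(C2CCCC1CCC2)C[C@@H](C)[C@@H](O[Si](C)(C)C(C)(C)C)C[C@@H](O[Si](C)(C)C(C)(C)C)[C@@H](C)CB1C2CCCC1CCC2 | intermediate
9 | meso-(2R,3S,5R,6S)-3,5-bis(tert-butyldimethylsilyloxy)-2,6-dimethylheptane-1,7-diol | OC[C@@H](C)[C@@H](O[Si](C)(C)C(C)(C)C)C[C@@H](O[Si](C)(C)C(C)(C)C)[C@@H](C)CO | intermediate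
10 | (2R,3S,5R,6S)-3,5-bis(tert-butyldimethylsilyloxy)-7-hydroxy-2,6-dimethylheptyl acetate | CC(=O)OC[C@@H](C)[C@@H](O[Si](C)(C)C(C)(C)C)C[C@@H](O[Si](C)(C)C(C)(C)C)[C@@H](C)CO | intermediate
11 | (2R,3S,5R,6R)-3,5-bis(tert-butyldimethylsilyloxy)-2,6-dimethyl-7-oxoheptyl acetate | CC(=O)OC[C@@H](C)[C@@H](O[Si](C)(C)C(C)(C)C)C[C@@H](O[Si](C)(C)C(C)(C)C)[C@@H](C)C=O | intermediate
12 | 2-(triphenylphosphoranylidene)acetaldehyde | O=CC=P(c1ccccc1)(c1ccccc1)c1ccccc1 | starting material
13 | (2R,3S,5R,6S,7E)-3,5-bis(tert-butyldimethylsilyloxy)-2,6-dimethyl-9-oxonon-7-en-1-yl acetate | CC(=O)OC[C@@H](C)[C@@H](O[Si](C)(C)C(C)(C)C)C[C@@H](O[Si](C)(C)C(C)(C)C)[C@@H](C)/C=C/C=O | intermediate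
14 | ethyl 2-(triphenylphosphoranylidene)propanoate | CCOC(=O)C(C)=P(c1ccccc1)(c1ccccc1)c1ccccc1 | starting material
15 | ethyl (2E,4E,6S,7R,9S,10R)-11-acetoxy-7,9-bis(tert-butyldimethylsilyloxy)-2,6,10-trimethylundeca-2,4-dienoate | CC(=O)OC[C@@H](C)[C@@H](O[Si](C)(C)C(C)(C)C)C[C@@H](O[Si](C)(C)C(C)(C)C)[C@@H](C)/C=C/C=C(\C)C(=O)OCC | intermediate
16 | ethyl (2E,4E,6S,7R,9S,10R)-7,9-bis(tert-butyldimethylsilyloxy)-11-hydroxy-2,6,10-trimethylundeca-2,4-dienoate | OC[C@@H](C)[C@@H](O[Si](C)(C)C(C)(C)C)C[C@@H](O[Si](C)(C)C(C)(C)C)[C@@H](C)/C=C/C=C(\C)C(=O)OCC | intermediate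
17 | ethyl (2E,4E,6S,7R,9S,10S)-7,9-bis(tert-butyldimethylsilyloxy)-2,6,10-trimethyl-11-oxoundeca-2,4-dienoate | O=C[C@@H](C)[C@@H](O[Si](C)(C)C(C)(C)C)C[C@@H](O[Si](C)(C)C(C)(C)C)[C@@H](C)/C=C/C=C(\C)C(=O)OCC | intermediate
18 | 2-methyl-1,3-oxazole-4-carbaldehyde | Cc1nc(C=O)co1 | starting material
19 | 2-(triphenylphosphoranylidene)propanal | CC(C=O)=P(c1ccccc1)(c1ccccc1)c1ccccc1 | starting material
20 | (2E)-2-methyl-3-(2-methyl-1,3-oxazol-4-yl)prop-2-enal | O=C/C(C)=C/c1coc(C)n1 | intermediate
21 | 4-[(1E,3E)-4-iodo-2-methylbuta-1,3-dien-1-yl]-2-methyl-1,3-oxazole | I/C=C/C(C)=C/c1coc(C)n1 | intermediate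
22 | propyne | CC#C | starting material
23 | 2-methyl-4-[(1E,3E)-2-methylhepta-1,3-dien-5-yn-1-yl]-1,3-oxazole | CC#C/C=C/C(C)=C/c1coc(C)n1 | intermediate
24 | chlorobis(cyclopentadienyl)[(2E,4E,6E)-6-methyl-7-(2-methyl-1,3-oxazol-4-yl)hepta-2,4,6-trien-2-yl]zirconium (formed in the flask) | CC(/C=C/C=C(\C)[Zr](Cl)(C1C=CC=C1)C1C=CC=C1)=C\c1coc(C)n1 | intermediate
25 | 4-[(1E,3E,5E)-6-iodo-2-methylhepta-1,3,5-trien-1-yl]-2-methyl-1,3-oxazole | CC(/C=C/C=C(\C)I)=C\c1coc(C)n1 | intermediate
26 | dichloro[(2E,4E,6E)-6-methyl-7-(2-methyl-1,3-oxazol-4-yl)hepta-2,4,6-trien-2-yl]chromium (formed in the flask) | CC(/C=C/C=C(\C)[Cr](Cl)Cl)=C\c1coc(C)n1 | intermediate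
27 | ethyl (2E,4E,6S,7R,9S,10R,11R,12E,14E,16E)-7,9-bis(tert-butyldimethylsilyloxy)-11-hydroxy-2,6,10,12,16-pentamethyl-17-(2-methyl-1,3-oxazol-4-yl)heptadeca-2,4,12,14,16-pentaenoate | CC(/C=C/C=C(\C)[C@H](O)[C@@H](C)[C@@H](O[Si](C)(C)C(C)(C)C)C[C@@H](O[Si](C)(C)C(C)(C)C)[C@@H](C)/C=C/C=C(\C)C(=O)OCC)=C\c1coc(C)n1 | intermediate
28 | ethyl (2E,4E,6S,7R,9S,10S,11R,12E,14E,16E)-7,9,11-trihydroxy-2,6,10,12,16-pentamethyl-17-(2-methyl-1,3-oxazol-4-yl)heptadeca-2,4,12,14,16-pentaenoate | CC(/C=C/C=C(\C)[C@H](O)[C@@H](C)[C@@H](O)C[C@@H](O)[C@@H](C)/C=C/C=C(\C)C(=O)OCC)=C\c1coc(C)n1 | intermediate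
29 | (2E,4E,6S,7R,9S,10S,11R,12E,14E,16E)-7,9,11-trihydroxy-2,6,10,12,16-pentamethyl-17-(2-methyl-1,3-oxazol-4-yl)heptadeca-2,4,12,14,16-pentaenoic acid | CC(/C=C/C=C(\C)[C@H](O)[C@@H](C)[C@@H](O)C[C@@H](O)[C@@H](C)/C=C/C=C(\C)C(=O)O)=C\c1coc(C)n1 | target

## Step count and least certain steps

Total step count: 17. Longest linear sequence: 13 steps (steps 1–10 and 15–17); the triene branch (steps 11–14) joins at step 15.

**Step 5 (key step).** The acyl transfer may be slow or poorly selective, because a bulky silyloxy group sits two carbons from each reacting hydroxymethyl group and may not fit the binding channel of the enzyme; the enantiotopic preference could also be opposite to the one assumed. The fallback differentiates the arms chemically through diastereomers. It sets out from 9: esterification with one equivalent of (S)-2-methoxy-2-phenylacetic acid (DCC, DMAP, CH2Cl2) gives two separable monoesters. These are [(2R,3S,5R,6S)-3,5-bis(tert-butyldimethylsilyloxy)-7-hydroxy-2,6-dimethylheptyl] (2S)-2-methoxy-2-phenylacetate F1 (ester on the C11 arm) and its arm isomer [(2S,3R,5S,6R)-3,5-bis(tert-butyldimethylsilyloxy)-7-hydroxy-2,6-dimethylheptyl] (2S)-2-methoxy-2-phenylacetate F2 (ester on the C5 arm). F2 is returned to 9 with K2CO3 in ethanol. F1 is carried through the chemistry of steps 6 to 8: the aldehyde [(2R,3S,5R,6R)-3,5-bis(tert-butyldimethylsilyloxy)-2,6-dimethyl-7-oxoheptyl] (2S)-2-methoxy-2-phenylacetate F3, the enal [(2R,3S,5R,6S,7E)-3,5-bis(tert-butyldimethylsilyloxy)-2,6-dimethyl-9-oxonon-7-en-1-yl] (2S)-2-methoxy-2-phenylacetate F4, and the dienoate ethyl (2E,4E,6S,7R,9S,10R)-7,9-bis(tert-butyldimethylsilyloxy)-11-[(2S)-2-methoxy-2-phenylacetoxy]-2,6,10-trimethylundeca-2,4-dienoate F5. Transesterification of F5 with K2CO3 in ethanol comes back to the route at 16. Using the enantiomeric acid or the other diastereomer covers either topicity.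

**Step 15.** Facial selectivity in the addition of the alkenylchromium species to the α-methyl aldehyde may be poor, because such closed transition states follow Felkin control less strictly than open ones. The fallback sets C11 by reduction instead of by C–C bond formation. It sets out from 27 as obtained (both C11 configurations): Dess–Martin oxidation gives the cross-conjugated ketone ethyl (2E,4E,6S,7R,9S,10S,12E,14E,16E)-7,9-bis(tert-butyldimethylsilyloxy)-2,6,10,12,16-pentamethyl-17-(2-methyl-1,3-oxazol-4-yl)-11-oxoheptadeca-2,4,12,14,16-pentaenoate F6. Corey–Bakshi–Shibata reduction ((S)-2-methyl-CBS-oxazaborolidine, catecholborane, −78 °C), with the 2-substituted alkenyl arm as the large group, should return the 11R alcohol, and the route is rejoined at 27.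

**Step 14.** Regiocontrol of the Zr–H addition to the conjugated dienyne may be incomplete (zirconium at C13 instead of C12), or the diene may be hydrozirconated in competition. The fallback avoids the iodide altogether. It sets out from 23, which is coupled directly with aldehyde 17 in a nickel-catalysed reductive enyne–aldehyde coupling (Ni(cod)2 as the source of zerovalent nickel, a trialkylphosphine, Et3B). This reaction type forms the C–C bond at the alkyne carbon remote from the alkene with syn delivery of hydrogen, and it comes back to the route at 27 without any new compound. The C11 configuration may then need the oxidation–reduction described for step 15.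

**Step 1.** Conjugate addition and oligomerisation may compete under the strongly basic conditions, since the amide base or the enolate can add to the unhindered β-carbon of 1; retro-aldol cleavage on work-up is also possible. The fallback builds the β-hydroxy enone without an enone enolate. It sets out from 2: aldol addition of the lithium enolate of N-methoxy-N-methylacetamide gives the Weinreb amide 3-hydroxy-N-methoxy-N,4-dimethylpent-4-enamide F7. Excess isopropenylmagnesium bromide then converts F7 into the ketone, rejoining the route at 4.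

## Further compounds

F1 | step 5 | [(2R,3S,5R,6S)-3,5-bis(tert-butyldimethylsilyloxy)-7-hydroxy-2,6-dimethylheptyl] (2S)-2-methoxy-2-phenylacetate | CO[C@@H](c1ccccc1)C(=O)OC[C@@H](C)[C@@H](O[Si](C)(C)C(C)(C)C)C[C@@H](O[Si](C)(C)C(C)(C)C)[C@@H](C)CO
F2 | step 5 | [(2S,3R,5S,6R)-3,5-bis(tert-butyldimethylsilyloxy)-7-hydroxy-2,6-dimethylheptyl] (2S)-2-methoxy-2-phenylacetate | OC[C@@H](C)[C@@H](O[Si](C)(C)C(C)(C)C)C[C@@H](O[Si](C)(C)C(C)(C)C)[C@@H](C)COC(=O)[C@@H](OC)c1ccccc1
F3 | step 5 | [(2R,3S,5R,6R)-3,5-bis(tert-butyldimethylsilyloxy)-2,6-dimethyl-7-oxoheptyl] (2S)-2-methoxy-2-phenylacetate | CO[C@@H](c1ccccc1)C(=O)OC[C@@H](C)[C@@H](O[Si](C)(C)C(C)(C)C)C[C@@H](O[Si](C)(C)C(C)(C)C)[C@@H](C)C=O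
F4 | step 5 | [(2R,3S,5R,6S,7E)-3,5-bis(tert-butyldimethylsilyloxy)-2,6-dimethyl-9-oxonon-7-en-1-yl] (2S)-2-methoxy-2-phenylacetate | CO[C@@H](c1ccccc1)C(=O)OC[C@@H](C)[C@@H](O[Si](C)(C)C(C)(C)C)C[C@@H](O[Si](C)(C)C(C)(C)C)[C@@H](C)/C=C/C=O
F5 | step 5 | ethyl (2E,4E,6S,7R,9S,10R)-7,9-bis(tert-butyldimethylsilyloxy)-11-[(2S)-2-methoxy-2-phenylacetoxy]-2,6,10-trimethylundeca-2,4-dienoate | CO[C@@H](c1ccccc1)C(=O)OC[C@@H](C)[C@@H](O[Si](C)(C)C(C)(C)C)C[C@@H](O[Si](C)(C)C(C)(C)C)[C@@H](C)/C=C/C=C(\C)C(=O)OCC
F6 | step 15 | ethyl (2E,4E,6S,7R,9S,10S,12E,14E,16E)-7,9-bis(tert-butyldimethylsilyloxy)-2,6,10,12,16-pentamethyl-17-(2-methyl-1,3-oxazol-4-yl)-11-oxoheptadeca-2,4,12,14,16-pentaenoate | CC(/C=C/C=C(\C)C(=O)[C@@H](C)[C@@H](O[Si](C)(C)C(C)(C)C)C[C@@H](O[Si](C)(C)C(C)(C)C)[C@@H](C)/C=C/C=C(\C)C(=O)OCC)=C\c1coc(C)n1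
F0 | step 14 | none | none
F7 | step 1 | 3-hydroxy-N-methoxy-N,4-dimethylpent-4-enamide (racemic) | CC(=C)C(O)CC(=O)N(C)OC
A1 | alternative 1 | (4R)-4-benzyl-3-[(2R,3R,4E)-3-hydroxy-5-iodo-2,4-dimethylpent-4-enoyl]-1,3-oxazolidin-2-one | I/C=C(\C)[C@H](O)[C@@H](C)C(=O)N1C(=O)OC[C@H]1Cc1ccccc1
A2 | alternative 2 | (3R,4R,5E,7E,9E)-4-[(4-methoxyphenyl)methoxy]-3,5,9-trimethyl-10-(2-methyl-1,3-oxazol-4-yl)deca-5,7,9-trien-2-one | CC(/C=C/C=C(\C)[C@H](OCc1ccc(OC)cc1)[C@@H](C)C(C)=O)=C\c1coc(C)n1
A3 | alternative 2 | ethyl (2E,4E,6S)-2,6-dimethyl-7-oxohepta-2,4-dienoate | O=C[C@@H](C)/C=C/C=C(\C)C(=O)OCC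
A4 | alternative 3 | propane-1,3-diol | OCCCO
A5 | alternative 3 | (3R,4S,6S,7R)-3,7-dimethylnona-1,8-diene-4,6-diol | C=C[C@@H](C)[C@@H](O)C[C@H](O)[C@H](C)C=C
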